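## The problem

Target **29** is a sesquineolignan. An olivil-type oxolane (ring A: O1, C2H2, C3, C4, C5) is joined through C5 to the benzo ring (ring B) of a 2-aryl-3-(hydroxymethyl)-2,3-dihydrobenzofuran (ring C: O1', C2', C3', C3a', C7a'). Ring A has three contiguous stereocentres: the tertiary carbinol C3 (S) with a 4-hydroxy-3-methoxybenzyl group, C4 (R) with CH2OH and C5 (R) with the aryl group. The three carbon substituents lie on one face and the hydroxyl on the other, so this is the crowded arrangement. Ring C has C2' (R) and C3' (R) with the guaiacyl ring and CH2OH cis, which is the kinetic and not the thermodynamic isomer. Inside ring A the centres can relay (C3 can direct C4, and both can direct C5), but the two clusters sit para to each other across ring B and cannot control one another, so ring C needs reagent control. The fragile spots are the cis ring C (C3' epimerizes at the ester or aldehyde level; the C2'–O1' bond of a p-hydroxybenzyl aryl ether opens through a quinone methide in acid or base), the benzylic C5–O1 ether (ionization, hydrogenolysis), the two phenols and the tertiary alcohol. A late closure of ring C is possible because the C2'–C3' bond joins an O-benzylic methine (C2', between O1' and the guaiacyl ring) to a carbon (C3') that is attached to C3a' and bears a carboxyl-level carbon. C3' can therefore be the carbene carbon of an aryldiazoacetate, and the C2'–H bond of an aryl benzyl ether lies in the 1,5 relationship (C3'–C3a'–C7a'–O1'–C2') needed for insertion.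

## Retrosynthesis

**29 ⇒ 28 ⇒ 27.** No skeletal bond is cut. The two phenols, the primary and the tertiary hydroxyl of ring A go back to silyl ethers (aryl TIPS, primary TBS, tertiary TES), and the C3' hydroxymethyl goes back to a methyl ester. This gives the cis ester **27**, the direct product type of a carbenoid insertion. The forward steps must reduce the ester without base and free the phenols without leaving a phenoxide next to C2' for long.

**27 ⇒ 26.** The C2'–C3' bond is cut and ring C is opened. Cutting O1'–C2' instead would require substitution at an ionizable benzylic carbon, and an oxidative phenol coupling would give the trans ring. The C–C cut removes both ring C stereocentres at once and leaves a diazoacetate and a benzyl ether on ring B of an otherwise complete molecule. The forward reaction must deliver kinetic cis selectivity and absolute control from the catalyst alone.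

**26 ⇒ 25 ⇒ 24 ⇒ 23 ⇒ 21.** The diazo group comes from diazo transfer to the arylacetate **25**. Its two-carbon chain comes from an allyl group by oxidative cleavage (aldehyde **23**, acid **24**). An allyl group is preferred to a masked acetate because it is inert to an aryllithium and to BF3·OEt2 and can be placed ortho to the phenol oxygen by rearrangement.

**21 ⇒ 20 ⇒ 14 + 18.** The C5–aryl bond and the C5–H bond are cut. Aryllithium **19**, made from bromide **18**, adds to lactone **14** to give lactol **20**, and hydride delivery to the derived oxocarbenium ion sets C5. The neighbouring cut, closing ring A by C–O bond formation from an open diol, would need a separate, reagent-controlled C5 carbinol. Here C5 is set by C3 and C4: hydride enters anti to the C4 substituent and syn to the C3 oxygen, which places the aryl group cis to both carbon substituents. The precursors are an achiral aryl bromide and a lactone with two stereocentres.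

**18 ⇒ 17 + 4; 17 ⇒ 16 ⇒ 15.** The benzyl ether O–CH2 bond is cut. Installing this ether before metalation lets it serve both as the protecting group of the ring B phenol and as the later C–H donor, which saves a protection and deprotection pair. Phenol **17** follows from O-allylation of **15** to **16** and aromatic Claisen rearrangement, whose regiochemistry is fixed by the substitution pattern.

**14 ⇒ 12 ⇒ 10.** The bond between the lactone α-carbon and the hydroxymethyl carbon is cut (aldol of dianion **11** with a one-carbon aldehyde). Bringing this carbon in earlier, by anti-selective C3 alkylation of a malate ester, would place it cis to the hydroxyl on the lactone ring, which is the wrong relationship. The dianion aldol is expected to place it trans, as needed, and the alkoxide cannot be eliminated.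

**10 ⇒ 8 ⇒ 6 + 4; 6 ⇒ 5.** The bond from the carbinol carbon to the benzyl group is cut. (S)-Malic acid **5** supplies the carbinol carbon. Its tert-butyl acetal **6** stores the configuration while the ring enolate **7** is benzylated by **4** with retention to give **8**. The two carboxyl carbons are then told apart by reduction (**9**), which gives the β-hydroxy lactone **10**. This takes the quaternary stereocentre from the chiral pool in three steps.

**4 ⇒ 3 ⇒ 2 ⇒ 1.** The benzylic bromide used in both alkylations comes from vanillin **1** by silylation, reduction and bromination.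

## Roads not taken

**Alternative 1:** Ring A is built on a preformed ring C. The cut runs through the C4–C5 bond and the lactone C–O bond. The cis-dihydrobenzofuran aldehyde A1 is combined with the γ-(silyloxymethyl) 2-(methoxycarbonyl)allylboronate A2 under a chiral Lewis or Brønsted acid, and the homoallylic alcohol lactonizes to the cis α-methylene lactone A3.
- Merits: the cis C4/C5 relationship follows stereospecifically from the geometry of A2 (silyloxymethyl cis to the boron-bearing carbon) through a closed transition state. That is a firmer basis than the facial hydride delivery used here. Ring C could also be made early, on simple material, where a failed insertion costs little.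
- Weak points: A1 is an electron-rich, poorly electrophilic aldehyde, and its ring C is an acid-labile p-silyloxybenzyl aryl ether, so the acid that accelerates the allylboration threatens cis-to-trans isomerization. After A3 the tertiary carbinol must still be made (epoxidation of the methylene group, opening with an aryl cuprate) and the lactone carbonyl must be reduced to the C2 methylene. That is at least four more operations in the presence of the fragile ring.
- Comparison: the chosen plan cannot match the stereospecificity at C4/C5. Against that, it has ring A at its final oxidation level as soon as it is formed and exposes the cis ring C to only two mild steps.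

**Alternative 2:** Ring C is closed at the other bond, O1'–C2'. A syn aldol sets both carbons and leads to the phenol diol A4. Mitsunobu activation of the benzylic hydroxyl lets the ortho phenol displace it with inversion to give the cis-dihydrobenzofuran acetal A5, from whose aldehyde ring A would then be grown.
- Merits: ordinary reagents, no diazo compound and no rhodium. The absolute configuration comes from an auxiliary-controlled aldol whose diastereomers can be purified, which is at least as dependable as catalyst control. The outcome of an SN2 closure is easy to predict.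
- Weak points: the carbon to be inverted is benzylic and para to an oxygen substituent. Even with the deactivating pivalate, the activated alcohol can ionize to a quinone-methide-like cation, and any SN1 share gives the thermodynamically preferred trans ring. Aldols of arylacetates with electron-rich benzaldehydes are prone to retro-aldol and epimerization. The sequence to A4 is long, and A5 is only the ring B/ring C half.
- Comparison: this road is better in cost and scalability. The chosen plan sets the kinetic cis geometry in the insertion transition state, forms a C–C bond instead of substituting at an ionizable centre, and closes ring C last.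

**Alternative 3:** The cut goes through three bonds around the C3–C4 edge of ring A. The propargylic alcohol A6, from asymmetric alkynylation of A1, is deprotonated and undergoes copper-catalysed anti carbomagnesiation with a silylmethyl Grignard reagent. Carboxylation of the vinylmagnesium and acidic work-up form the C4–CH2Si bond, the bond to the new carbonyl carbon and the lactone C–O bond, giving the butenolide A7 in one flask. Conjugate reduction, enolate hydroxylation, oxidation of the C–Si bond and removal of the carbonyl oxygen would complete ring A.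
- Merits: no other road assembles the carbon skeleton of ring A so quickly. The all-cis arrangement is plausible because each later reagent would approach anti to the C5 aryl group.
- Weak points: all three ring A centres then depend on the single carbinol of A6, set by reagent control on a complex aldehyde. The propargylic, benzylic CH2 of A6 can isomerize to the allene under the basic conditions. Conjugate reduction of a tetrasubstituted butenolide is difficult. The peroxide and fluoride used to oxidize the C–Si bond do not suit aryl silyl ethers. The lactone carbonyl must again be removed, and every step is run with ring C present.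
- Comparison: in bond-forming economy this road is better. The chosen plan answers with ring A stereocentres relayed from the chiral pool and with the fragile cis ring made at the end.

Key step: step 18

Assumption: Rh2(S-PTTL)4 is taken to give the (2R,3S) cis ester **27**, by analogy with simple 2-(benzyloxy)phenyl diazoacetates; if the first run shows the opposite sense, the mirror-image catalyst Rh2(R-PTTL)4 is used and nothing else changes.

Abbreviations: Ar = 3-methoxy-4-(triisopropylsilyloxy)phenyl; TIPS = triisopropylsilyl; TBS = tert-butyldimethylsilyl; TES = triethylsilyl; TBSOCH2 = (tert-butyldimethylsilyloxy)methyl; PTTL = N-phthaloyl-tert-leucinate. Oxolane locants in the names of 20–29 follow ring A of the target; lactones 10–14 use oxolan-2-one locants.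

## Steps

Step 1
Reactants: 1 vanillin (4-hydroxy-3-methoxybenzaldehyde)
Product: 2 3-methoxy-4-(triisopropylsilyloxy)benzaldehyde
Conditions: TIPSCl, imidazole, DMF, 0 °C to rt
Reagents that add atoms: chlorotriisopropylsilane, CC(C)[Si](Cl)(C(C)C)C(C)C
Why: Imidazole-promoted O-silylation of a phenol; the bulky TIPS aryl ether is chosen because it must outlast carbonate, lithium amides, borohydride, an organolithium and BF3·OEt2 before fluoride removes it.

Step 2
Reactants: 2 3-methoxy-4-(triisopropylsilyloxy)benzaldehyde
Product: 3 [3-methoxy-4-(triisopropylsilyloxy)phenyl]methanol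
Conditions: NaBH4, MeOH, 0 °C
Reagents that add atoms: none
Why: Borohydride reduction of an aromatic aldehyde; nothing else in 2 is reducible.

Step 3
Reactants: 3 [3-methoxy-4-(triisopropylsilyloxy)phenyl]methanol
Product: 4 4-(bromomethyl)-2-methoxy-1-(triisopropylsilyloxy)benzene (ArCH2Br)
Conditions: CBr4, PPh3, CH2Cl2, 0 °C
Reagents that add atoms: carbon tetrabromide, BrC(Br)(Br)Br
Why: Appel bromination under neutral conditions, which an ionizable p-silyloxybenzyl alcohol tolerates; the bromide is used soon after a short silica filtration.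

Step 4
Reactants: 5 (S)-malic acid
Product: 6 2-[(2S,4S)-2-tert-butyl-5-oxo-1,3-dioxolan-4-yl]acetic acid (cis)
Conditions: t-BuCHO, TsOH (cat.), H2SO4 (cat.), pentane, reflux, water separator
Reagents that add atoms: pivalaldehyde, CC(C)(C)C=O
Why: Acid-catalysed acetalization of the α-hydroxy acid unit gives the five-membered dioxolanone; the cis isomer is the thermodynamic product and is purified by crystallization, so the new acetal centre (S) stores the configuration of the malic acid carbinol.

Step 5
Reactants: 6 2-[(2S,4S)-2-tert-butyl-5-oxo-1,3-dioxolan-4-yl]acetic acid; 4 ArCH2Br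
Product: 8 2-[(2S,4S)-4-(ArCH2)-2-tert-butyl-5-oxo-1,3-dioxolan-4-yl]acetic acid (benzyl trans to tert-butyl), via dilithium enolate carboxylate 7 (not isolated)
Conditions: LiN(SiMe3)2 (2.2 equiv), THF, −78 °C; then 4, −78 to −30 °C; dilute HCl work-up
Reagents that add atoms: none
Why: Enolate alkylation by the self-regeneration-of-stereocentres principle: the planar ring enolate is attacked by the benzylic bromide on the face opposite the tert-butyl group, so the benzyl group replaces the former hydrogen with overall retention and the quaternary carbinol carbon is formed as the (S) centre.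

Step 6
Reactants: 8 2-[(2S,4S)-4-(ArCH2)-2-tert-butyl-5-oxo-1,3-dioxolan-4-yl]acetic acid
Product: 10 (4S)-4-(ArCH2)-4-hydroxyoxolan-2-one, via dihydroxy acid 9 (not isolated)
Conditions: LiBH4 (4 equiv), THF, 0 °C to rt; then 2 M HCl, rt
Reagents that add atoms: none
Why: Chemoselective borohydride reduction of an ester beside a carboxylate (half-ester logic): the first hydride only deprotonates the acid, the acylal carbonyl is reduced to CH2OH with release of the acetal carbon as neopentyl alcohol, and acidification closes the γ-lactone onto the untouched carboxyl; the quaternary centre is not involved.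

Step 7
Reactants: 10 (4S)-4-(ArCH2)-4-hydroxyoxolan-2-one
Product: 12 (3S,4S)-4-(ArCH2)-4-hydroxy-3-(hydroxymethyl)oxolan-2-one (CH2OH trans to OH), via dilithium alkoxide enolate 11 (not isolated)
Conditions: LiN(i-Pr)2 (2.3 equiv), THF, −78 to −40 °C; CH2O (gas), −78 °C; AcOH, −78 °C
Reagents that add atoms: formaldehyde, C=O
Why: Aldol reaction of a β-hydroxy lactone dianion (Fráter–Seebach type): the lithium alkoxide shields its own face of the enolate and cannot be eliminated, so formaldehyde should enter anti to the C–O bond and set the α-carbon (S) with CH2OH trans to the hydroxyl and cis to the benzyl group.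

Step 8
Reactants: 12 (3S,4S)-4-(ArCH2)-4-hydroxy-3-(hydroxymethyl)oxolan-2-one
Product: 14 (3S,4S)-3-(TBSOCH2)-4-(ArCH2)-4-(triethylsilyloxy)oxolan-2-one, via mono-TBS ether 13 (not isolated)
Conditions: TBSOTf (1.05 equiv), 2,6-lutidine, CH2Cl2, −78 °C; then TESOTf (1.5 equiv), −78 to 0 °C
Reagents that add atoms: tert-butyldimethylsilyl trifluoromethanesulfonate, CC(C)(C)[Si](C)(C)OS(=O)(=O)C(F)(F)F; triethylsilyl trifluoromethanesulfonate, CC[Si](CC)(CC)OS(=O)(=O)C(F)(F)F
Why: Sequential silylation with silyl triflates: the primary hydroxyl reacts at −78 °C and the hindered tertiary one only with the smaller TES triflate on warming; masking the tertiary hydroxyl prevents quenching of the aryllithium and retro-aldol cleavage later.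

Step 9
Reactants: 15 4-bromo-2-methoxyphenol
Product: 16 1-(allyloxy)-4-bromo-2-methoxybenzene
Conditions: allyl bromide, K2CO3, acetone, reflux
Reagents that add atoms: allyl bromide, C=CCBr
Why: Williamson ether synthesis on a phenol.

Step 10
Reactants: 16 1-(allyloxy)-4-bromo-2-methoxybenzene
Product: 17 2-allyl-4-bromo-6-methoxyphenol
Conditions: N,N-diethylaniline, 200 °C
Reagents that add atoms: none
Why: Aromatic Claisen rearrangement; only one ortho position is free and the para position is blocked by bromine, so a single regioisomer results.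

Step 11
Reactants: 17 2-allyl-4-bromo-6-methoxyphenol; 4 ArCH2Br
Product: 18 1-allyl-5-bromo-3-methoxy-2-(ArCH2O)benzene
Conditions: K2CO3, DMF, rt
Reagents that add atoms: none
Why: Williamson etherification with a reactive benzylic bromide; the ether is at once the protecting group of the ring B phenol and the C–H donor of the key step, and the TIPS aryl ether resists carbonate.

Step 12
Reactants: 18 1-allyl-5-bromo-3-methoxy-2-(ArCH2O)benzene; 14 (3S,4S)-3-(TBSOCH2)-4-(ArCH2)-4-(triethylsilyloxy)oxolan-2-one
Product: 20 (3S,4S)-5-[3-allyl-5-methoxy-4-(ArCH2O)phenyl]-4-(TBSOCH2)-3-(ArCH2)-3-(triethylsilyloxy)oxolan-5-ol (anomer mixture; ring form of the γ-hydroxy ketone), via aryllithium 19 (not isolated)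
Conditions: n-BuLi, THF, −78 °C; then 14, −78 °C; AcOH, −78 °C
Reagents that add atoms: none
Why: Bromine–lithium exchange is faster at −78 °C than attack on the benzyl ether or the allylic C–H; the aryllithium adds once to the lactone because the lithium hemiketalate is stable at this temperature, and the cold acidic quench prevents ring opening, silyl migration and β-elimination.

Step 13
Reactants: 20 the lactol from step 12
Product: 21 (3S,4R,5R)-5-[3-allyl-5-methoxy-4-(ArCH2O)phenyl]-4-(TBSOCH2)-3-(ArCH2)-3-(triethylsilyloxy)oxolane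
Conditions: Et3SiH, BF3·OEt2, CH2Cl2, −78 °C
Reagents that add atoms: none
Why: Ionic hydrogenation of a lactol: BF3 ionizes 20 to the aryl-stabilized oxocarbenium ion and Et3SiH delivers hydride to the face opposite the C4 CH2OTBS group and syn to the pseudoaxial C3 silyloxy group (inside attack on the envelope). This sets C5 (R) with the aryl group cis to both carbon substituents; the low temperature and excess silane keep the electron-rich benzyl ether and the C4 centre intact.

Step 14
Reactants: 21 the oxolane from step 13
Product: 23 (3S,4R,5R)-5-[5-methoxy-3-(2-oxoethyl)-4-(ArCH2O)phenyl]-4-(TBSOCH2)-3-(ArCH2)-3-(triethylsilyloxy)oxolane, via vicinal diol 22 (not isolated)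
Conditions: OsO4 (cat.), NaIO4, 2,6-lutidine, dioxane/H2O, rt
Reagents that add atoms: osmium tetroxide (oxygen carrier, re-formed by NaIO4), O=[Os](=O)(=O)=O; sodium periodate, [Na+].[O-]I(=O)(=O)=O
Why: Johnson–Lemieux oxidative cleavage of the only alkene; the lutidine buffer protects the silyl ethers and the crude arylacetaldehyde is oxidized at once.

Step 15
Reactants: 23 the arylacetaldehyde from step 14
Product: 24 (3S,4R,5R)-5-[3-(carboxymethyl)-5-methoxy-4-(ArCH2O)phenyl]-4-(TBSOCH2)-3-(ArCH2)-3-(triethylsilyloxy)oxolane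
Conditions: NaClO2, NaH2PO4, 2-methyl-2-butene, t-BuOH/H2O, 0 °C to rt
Reagents that add atoms: sodium chlorite, [Na+].[O-]Cl=O
Why: Pinnick oxidation; the alkene scavenger removes hypochlorite before it can chlorinate the electron-rich rings, and the buffered medium spares the silyl ethers.

Step 16
Reactants: 24 the arylacetic acid from step 15
Product: 25 (3S,4R,5R)-5-[5-methoxy-3-(2-methoxy-2-oxoethyl)-4-(ArCH2O)phenyl]-4-(TBSOCH2)-3-(ArCH2)-3-(triethylsilyloxy)oxolane
Conditions: TMSCHN2, MeOH/toluene, 0 °C
Reagents that add atoms: (trimethylsilyl)diazomethane, C[Si](C)(C)C=[N+]=[N-]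
Why: Methyl esterification of a carboxylic acid with (trimethylsilyl)diazomethane under neutral conditions.

Step 17
Reactants: 25 the methyl arylacetate from step 16
Product: 26 (3S,4R,5R)-5-[3-(1-diazo-2-methoxy-2-oxoethyl)-5-methoxy-4-(ArCH2O)phenyl]-4-(TBSOCH2)-3-(ArCH2)-3-(triethylsilyloxy)oxolane
Conditions: p-acetamidobenzenesulfonyl azide, DBU, MeCN, 0 °C to rt
Reagents that add atoms: 4-acetamidobenzenesulfonyl azide, CC(=O)Nc1ccc(cc1)S(=O)(=O)N=[N+]=[N-]
Why: Regitz diazo transfer to the benzylic ester enolate, the standard entry to aryldiazoacetates; anhydrous conditions and a short reaction time keep the aryl silyl ethers intact.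

Step 18
Reactants: 26 the aryldiazoacetate from step 17
Product: 27 methyl (2R,3S)-2-Ar-7-methoxy-5-[(3S,4R,5R)-4-(TBSOCH2)-3-(ArCH2)-3-(triethylsilyloxy)oxolan-5-yl]-2,3-dihydro-1-benzofuran-3-carboxylate (2,3-cis)
Conditions: Rh2(S-PTTL)4 (2 mol %), toluene, −60 °C
Reagents that add atoms: none
Why: The catalyst, a tetracarboxylate of divalent rhodium, takes up the diazo carbon of 26 and loses N2 to give a donor/acceptor rhodium carbene at C3'. The electrophilic carbene carbon inserts into the O-benzylic C2'–H bond through a concerted, asynchronous three-centre transition state with hydride-transfer character, forming C2'–C3' and releasing the catalyst; the closest known reaction type is the enantio- and cis-selective intramolecular C–H insertion of methyl 2-(2-benzyloxyphenyl)-2-diazoacetates under chiral dirhodium N-phthaloyl amino acid carboxylates. Ring C closes in the 1,5 mode, the only five-membered option, because C2'–H is the sole C–H held five atoms from the carbene carbon by the rigid C3a'–C7a'–O1' tether. C2' (R) and C3' (S in the ester, the same spatial arrangement as 3'R in 29) are set together: the cis relationship is kinetic, the aryl group and the ester both avoiding the ligand wall in the insertion transition state, and the absolute sense comes from the (S)-tert-leucinate ligands, the ring A centres being too remote to interfere. The step needs selectivity for C–H insertion over O–H insertion, carbene dimerization and attack on the arenes; this is secured by silylating every hydroxyl, by the activation of the target C–H through O1' and the electron-rich aryl group, by its intramolecular position and by low temperature in a non-coordinating solvent. Because acid or base would turn the cis ester into the trans isomer, the product is handled neutrally and reduced at once.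

Step 19
Reactants: 27 the cis ester from step 18
Product: 28 [(2R,3R)-2-Ar-7-methoxy-5-[(3S,4R,5R)-4-(TBSOCH2)-3-(ArCH2)-3-(triethylsilyloxy)oxolan-5-yl]-2,3-dihydro-1-benzofuran-3-yl]methanol (2,3-cis)
Conditions: i-Bu2AlH, CH2Cl2, −78 to −20 °C; aqueous potassium sodium tartrate
Reagents that add atoms: none
Why: Reduction of an ester to the primary alcohol with a neutral aluminium hydride at low temperature; no base is present, so the cis C3' centre is kept and the silyl ethers are untouched.

Step 20
Reactants: 28 the alcohol from step 19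
Product: 29 (3S,4R,5R)-5-[(2R,3R)-2-(4-hydroxy-3-methoxyphenyl)-3-(hydroxymethyl)-7-methoxy-2,3-dihydro-1-benzofuran-5-yl]-3-[(4-hydroxy-3-methoxyphenyl)methyl]-4-(hydroxymethyl)oxolan-3-ol
Conditions: TBAF, AcOH, THF, 0 °C to rt
Reagents that add atoms: none
Why: Fluoride cleavage of all four silyl ethers; acetic acid buffers the phenoxides so that the p-hydroxybenzyl aryl ether of ring C is not opened to a quinone methide, and no stereocentre is touched.

## Compound list

1 | vanillin (4-hydroxy-3-methoxybenzaldehyde) | COc1cc(C=O)ccc1O | starting material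
2 | 3-methoxy-4-(triisopropylsilyloxy)benzaldehyde | COc1cc(C=O)ccc1O[Si](C(C)C)(C(C)C)C(C)C | intermediate
3 | [3-methoxy-4-(triisopropylsilyloxy)phenyl]methanol | COc1cc(CO)ccc1O[Si](C(C)C)(C(C)C)C(C)C | intermediate
4 | 4-(bromomethyl)-2-methoxy-1-(triisopropylsilyloxy)benzene (ArCH2Br) | COc1cc(CBr)ccc1O[Si](C(C)C)(C(C)C)C(C)C | intermediate
5 | (S)-malic acid | OC(=O)C[C@H](O)C(=O)O | starting material
6 | 2-[(2S,4S)-2-tert-butyl-5-oxo-1,3-dioxolan-4-yl]acetic acid (cis) | OC(=O)C[C@@H]1O[C@H](C(C)(C)C)OC1=O | intermediate
7 | dilithium salt of 6 (carboxylate and ring enolate; acetal centre S retained) | [Li]OC(=O)CC1=C(O[Li])O[C@@H](C(C)(C)C)O1 | intermediate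
8 | 2-[(2S,4S)-4-(ArCH2)-2-tert-butyl-5-oxo-1,3-dioxolan-4-yl]acetic acid | OC(=O)C[C@]1(Cc2ccc(O[Si](C(C)C)(C(C)C)C(C)C)c(OC)c2)O[C@H](C(C)(C)C)OC1=O | intermediate
9 | (3S)-3-(ArCH2)-3,4-dihydroxybutanoic acid (lithium salt in the flask) | OC(=O)C[C@@](O)(Cc1ccc(O[Si](C(C)C)(C(C)C)C(C)C)c(OC)c1)CO | intermediate
10 | (4S)-4-(ArCH2)-4-hydroxyoxolan-2-one | O=C1C[C@@](O)(Cc2ccc(O[Si](C(C)C)(C(C)C)C(C)C)c(OC)c2)CO1 | intermediate
11 | dilithium alkoxide enolate of 10 | [Li]OC1=C[C@@](O[Li])(Cc2ccc(O[Si](C(C)C)(C(C)C)C(C)C)c(OC)c2)CO1 | intermediate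
12 | (3S,4S)-4-(ArCH2)-4-hydroxy-3-(hydroxymethyl)oxolan-2-one | O=C1[C@@H](CO)[C@@](O)(Cc2ccc(O[Si](C(C)C)(C(C)C)C(C)C)c(OC)c2)CO1 | intermediate
13 | (3S,4S)-3-(TBSOCH2)-4-(ArCH2)-4-hydroxyoxolan-2-one | O=C1[C@@H](CO[Si](C)(C)C(C)(C)C)[C@@](O)(Cc2ccc(O[Si](C(C)C)(C(C)C)C(C)C)c(OC)c2)CO1 | intermediate
14 | (3S,4S)-3-(TBSOCH2)-4-(ArCH2)-4-(triethylsilyloxy)oxolan-2-one | O=C1[C@@H](CO[Si](C)(C)C(C)(C)C)[C@@](O[Si](CC)(CC)CC)(Cc2ccc(O[Si](C(C)C)(C(C)C)C(C)C)c(OC)c2)CO1 | intermediate
15 | 4-bromo-2-methoxyphenol | COc1cc(Br)ccc1O | starting material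
16 | 1-(allyloxy)-4-bromo-2-methoxybenzene | COc1cc(Br)ccc1OCC=C | intermediate
17 | 2-allyl-4-bromo-6-methoxyphenol | COc1cc(Br)cc(CC=C)c1O | intermediate
18 | 1-allyl-5-bromo-3-methoxy-2-(ArCH2O)benzene | COc1cc(Br)cc(CC=C)c1OCc1ccc(O[Si](C(C)C)(C(C)C)C(C)C)c(OC)c1 | intermediate
19 | [3-allyl-5-methoxy-4-(ArCH2O)phenyl]lithium | [Li]c1cc(OC)c(OCc2ccc(O[Si](C(C)C)(C(C)C)C(C)C)c(OC)c2)c(CC=C)c1 | intermediate
20 | (3S,4S)-5-[3-allyl-5-methoxy-4-(ArCH2O)phenyl]-4-(TBSOCH2)-3-(ArCH2)-3-(triethylsilyloxy)oxolan-5-ol (anomer mixture) | OC1(c2cc(OC)c(OCc3ccc(O[Si](C(C)C)(C(C)C)C(C)C)c(OC)c3)c(c2)CC=C)[C@@H](CO[Si](C)(C)C(C)(C)C)[C@@](O[Si](CC)(CC)CC)(Cc2ccc(O[Si](C(C)C)(C(C)C)C(C)C)c(OC)c2)CO1 | intermediate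
21 | (3S,4R,5R)-5-[3-allyl-5-methoxy-4-(ArCH2O)phenyl]-4-(TBSOCH2)-3-(ArCH2)-3-(triethylsilyloxy)oxolane | COc1cc(C[C@@]2(O[Si](CC)(CC)CC)CO[C@@H](c3cc(OC)c(OCc4ccc(O[Si](C(C)C)(C(C)C)C(C)C)c(OC)c4)c(c3)CC=C)[C@H]2CO[Si](C)(C)C(C)(C)C)ccc1O[Si](C(C)C)(C(C)C)C(C)C | intermediate
22 | the 2,3-dihydroxypropyl analogue of 21 (diol epimers) | COc1cc(C[C@@]2(O[Si](CC)(CC)CC)CO[C@@H](c3cc(OC)c(OCc4ccc(O[Si](C(C)C)(C(C)C)C(C)C)c(OC)c4)c(c3)CC(O)CO)[C@H]2CO[Si](C)(C)C(C)(C)C)ccc1O[Si](C(C)C)(C(C)C)C(C)C | intermediate
23 | (3S,4R,5R)-5-[5-methoxy-3-(2-oxoethyl)-4-(ArCH2O)phenyl]-4-(TBSOCH2)-3-(ArCH2)-3-(triethylsilyloxy)oxolane | COc1cc(C[C@@]2(O[Si](CC)(CC)CC)CO[C@@H](c3cc(OC)c(OCc4ccc(O[Si](C(C)C)(C(C)C)C(C)C)c(OC)c4)c(c3)CC=O)[C@H]2CO[Si](C)(C)C(C)(C)C)ccc1O[Si](C(C)C)(C(C)C)C(C)C | intermediate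
24 | (3S,4R,5R)-5-[3-(carboxymethyl)-5-methoxy-4-(ArCH2O)phenyl]-4-(TBSOCH2)-3-(ArCH2)-3-(triethylsilyloxy)oxolane | COc1cc(C[C@@]2(O[Si](CC)(CC)CC)CO[C@@H](c3cc(OC)c(OCc4ccc(O[Si](C(C)C)(C(C)C)C(C)C)c(OC)c4)c(c3)CC(O)=O)[C@H]2CO[Si](C)(C)C(C)(C)C)ccc1O[Si](C(C)C)(C(C)C)C(C)C | intermediate
25 | (3S,4R,5R)-5-[5-methoxy-3-(2-methoxy-2-oxoethyl)-4-(ArCH2O)phenyl]-4-(TBSOCH2)-3-(ArCH2)-3-(triethylsilyloxy)oxolane | COc1cc(C[C@@]2(O[Si](CC)(CC)CC)CO[C@@H](c3cc(OC)c(OCc4ccc(O[Si](C(C)C)(C(C)C)C(C)C)c(OC)c4)c(c3)CC(=O)OC)[C@H]2CO[Si](C)(C)C(C)(C)C)ccc1O[Si](C(C)C)(C(C)C)C(C)C | intermediate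
26 | (3S,4R,5R)-5-[3-(1-diazo-2-methoxy-2-oxoethyl)-5-methoxy-4-(ArCH2O)phenyl]-4-(TBSOCH2)-3-(ArCH2)-3-(triethylsilyloxy)oxolane | COc1cc(C[C@@]2(O[Si](CC)(CC)CC)CO[C@@H](c3cc(OC)c(OCc4ccc(O[Si](C(C)C)(C(C)C)C(C)C)c(OC)c4)c(c3)C(=[N+]=[N-])C(=O)OC)[C@H]2CO[Si](C)(C)C(C)(C)C)ccc1O[Si](C(C)C)(C(C)C)C(C)C | intermediate
27 | methyl (2R,3S)-2-Ar-7-methoxy-5-[(3S,4R,5R)-4-(TBSOCH2)-3-(ArCH2)-3-(triethylsilyloxy)oxolan-5-yl]-2,3-dihydro-1-benzofuran-3-carboxylate (cis) | COc1cc(C[C@@]2(O[Si](CC)(CC)CC)CO[C@@H](c3cc(OC)c4c(c3)[C@H](C(=O)OC)[C@H](c3ccc(O[Si](C(C)C)(C(C)C)C(C)C)c(OC)c3)O4)[C@H]2CO[Si](C)(C)C(C)(C)C)ccc1O[Si](C(C)C)(C(C)C)C(C)C | intermediate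
28 | [(2R,3R)-2-Ar-7-methoxy-5-[(3S,4R,5R)-4-(TBSOCH2)-3-(ArCH2)-3-(triethylsilyloxy)oxolan-5-yl]-2,3-dihydro-1-benzofuran-3-yl]methanol (cis) | COc1cc(C[C@@]2(O[Si](CC)(CC)CC)CO[C@@H](c3cc(OC)c4c(c3)[C@H](CO)[C@H](c3ccc(O[Si](C(C)C)(C(C)C)C(C)C)c(OC)c3)O4)[C@H]2CO[Si](C)(C)C(C)(C)C)ccc1O[Si](C(C)C)(C(C)C)C(C)C | intermediate
29 | (3S,4R,5R)-5-[(2R,3R)-2-(4-hydroxy-3-methoxyphenyl)-3-(hydroxymethyl)-7-methoxy-2,3-dihydro-1-benzofuran-5-yl]-3-[(4-hydroxy-3-methoxyphenyl)methyl]-4-(hydroxymethyl)oxolan-3-ol (CNP0284796.1) | COc1cc(C[C@@]2(O)CO[C@@H](c3cc(OC)c4c(c3)[C@H](CO)[C@H](c3ccc(O)c(OC)c3)O4)[C@H]2CO)ccc1O | target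

## Step count and risks

Total steps: 20. Longest linear sequence: 16 steps (steps 1–3, 5–8 and 12–20, from vanillin 1).

**Step 18 (key step).** Most likely failure: erosion of cis selectivity and of catalyst control, because the very electron-rich O-benzylic C–H may react through a stepwise hydride-transfer pathway whose ion pair can rotate or fragment before the C–C bond forms; carbene dimerization is the second concern. Fallback (changes the electronic design of the substrate, not the catalyst): from ester 25, the two aryl TIPS ethers are removed selectively (TBAF, 2 equiv, THF, −20 °C) to give the bis-phenol F1. Both phenols are acylated (PivCl, Et3N, DMAP) to the bis-pivalate F2, and diazo transfer gives the diazo ester F3. The insertion is then run on this less electron-rich benzyl ether to give the cis ester bis-pivalate F4. i-Bu2AlH reduces the methyl ester and cleaves both pivalates to the triol F5, and buffered TBAF removes the TBS and TES groups, which rejoins the route at the target 29.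

**Step 7.** Most likely failure: poor facial selectivity in the aldol, because the benzyl group on the quaternary carbon shields the face that the alkoxide leaves open. Fallback (hydrogen, not carbon, is delivered, and from the hydroxyl face): from lactone 10, the dianion is formylated with ethyl formate to the hydroxymethylidene lactone F6, and the enol is silylated (TBSCl, Et3N) to the silyl enol ether F7. Hydroxyl-directed hydrogenation with [Ir(cod)(PCy3)(py)]PF6 adds H2 cis to the tertiary hydroxyl and so places CH2OTBS trans to it. This gives the mono-TBS ether 13, which is taken on with TESOTf to 14.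

**Step 12.** Most likely failure: deprotonation of the hindered lactone at its α-carbon by the aryllithium instead of addition, followed by β-elimination of the silyloxy group, or opening of the lithium hemiketalate with silyl migration. Fallback (an aldehyde instead of a lactone as the electrophile): lactone 14 is reduced with i-Bu2AlH (1.1 equiv, −78 °C) to the lactol F8. Aryllithium 19 (2 equiv, −78 °C) adds to its hydroxy aldehyde form to give the diol F9 as a mixture of carbinol epimers. MnO2 oxidizes only the benzylic alcohol, and the γ-hydroxy ketone closes to lactol 20, where the route is rejoined.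

**Step 13.** Most likely failure: incomplete facial selectivity of hydride delivery, epimerization at C4 through reversible proton loss from the oxocarbenium ion, or ionization of the electron-rich benzyl ether by BF3. Fallback (C5 set by a reagent-controlled ketone reduction, ring closed by substitution at the primary carbon): lactol 20 reacts through its open γ-hydroxy ketone form in a Corey–Bakshi–Shibata reduction (catecholborane, −78 °C, which spares the allyl group). The oxazaborolidine enantiomer that gives the (R)-carbinol is used; the product is the diol F10. The primary hydroxyl is sulfonylated selectively (TsCl, pyridine, DMAP) to the monotosylate F11, which on warming closes by 5-exo-tet attack of the benzylic hydroxyl, with retention at C5, to give 21.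

## Further compounds

F1 | step 18 | bis-phenol: 25 with both TIPS groups removed | COc1cc(C[C@@]2(O[Si](CC)(CC)CC)CO[C@@H](c3cc(OC)c(OCc4ccc(O)c(OC)c4)c(c3)CC(=O)OC)[C@H]2CO[Si](C)(C)C(C)(C)C)ccc1O
F2 | step 18 | bis-pivalate of F1 (both phenols acylated) | COc1cc(C[C@@]2(O[Si](CC)(CC)CC)CO[C@@H](c3cc(OC)c(OCc4ccc(OC(=O)C(C)(C)C)c(OC)c4)c(c3)CC(=O)OC)[C@H]2CO[Si](C)(C)C(C)(C)C)ccc1OC(=O)C(C)(C)C
F3 | step 18 | aryldiazoacetate from F2 | COc1cc(C[C@@]2(O[Si](CC)(CC)CC)CO[C@@H](c3cc(OC)c(OCc4ccc(OC(=O)C(C)(C)C)c(OC)c4)c(c3)C(=[N+]=[N-])C(=O)OC)[C@H]2CO[Si](C)(C)C(C)(C)C)ccc1OC(=O)C(C)(C)C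
F4 | step 18 | cis-(2R,3S)-dihydrobenzofuran methyl ester with both phenols as pivalates (analogue of 27) | COc1cc(C[C@@]2(O[Si](CC)(CC)CC)CO[C@@H](c3cc(OC)c4c(c3)[C@H](C(=O)OC)[C@H](c3ccc(OC(=O)C(C)(C)C)c(OC)c3)O4)[C@H]2CO[Si](C)(C)C(C)(C)C)ccc1OC(=O)C(C)(C)C
F5 | step 18 | 28 lacking both TIPS groups (free phenols and C3' CH2OH; TBS and TES retained) | COc1cc(C[C@@]2(O[Si](CC)(CC)CC)CO[C@@H](c3cc(OC)c4c(c3)[C@H](CO)[C@H](c3ccc(O)c(OC)c3)O4)[C@H]2CO[Si](C)(C)C(C)(C)C)ccc1O
F6 | step 7 | (4S)-4-(ArCH2)-4-hydroxy-3-(hydroxymethylidene)oxolan-2-one (enol of the 3-formyl lactone) | O=C1C(=CO)[C@@](O)(Cc2ccc(O[Si](C(C)C)(C(C)C)C(C)C)c(OC)c2)CO1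
F7 | step 7 | (4S)-3-[(tert-butyldimethylsilyloxy)methylidene]-4-(ArCH2)-4-hydroxyoxolan-2-one | O=C1C(=CO[Si](C)(C)C(C)(C)C)[C@@](O)(Cc2ccc(O[Si](C(C)C)(C(C)C)C(C)C)c(OC)c2)CO1
F8 | step 12 | (3S,4S)-3-(TBSOCH2)-4-(ArCH2)-4-(triethylsilyloxy)oxolan-2-ol (lactol, anomer mixture) | OC1[C@@H](CO[Si](C)(C)C(C)(C)C)[C@@](O[Si](CC)(CC)CC)(Cc2ccc(O[Si](C(C)C)(C(C)C)C(C)C)c(OC)c2)CO1
F9 | step 12 | (2R,3S)-1-[3-allyl-5-methoxy-4-(ArCH2O)phenyl]-2-(TBSOCH2)-3-(ArCH2)-3-(triethylsilyloxy)butane-1,4-diol (C1 epimers) | OC(c2cc(OC)c(OCc3ccc(O[Si](C(C)C)(C(C)C)C(C)C)c(OC)c3)c(c2)CC=C)[C@@H](CO[Si](C)(C)C(C)(C)C)[C@@](O[Si](CC)(CC)CC)(Cc2ccc(O[Si](C(C)C)(C(C)C)C(C)C)c(OC)c2)CO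
F10 | step 13 | (1R,2R,3S)-1-[3-allyl-5-methoxy-4-(ArCH2O)phenyl]-2-(TBSOCH2)-3-(ArCH2)-3-(triethylsilyloxy)butane-1,4-diol | O[C@@H](c2cc(OC)c(OCc3ccc(O[Si](C(C)C)(C(C)C)C(C)C)c(OC)c3)c(c2)CC=C)[C@@H](CO[Si](C)(C)C(C)(C)C)[C@@](O[Si](CC)(CC)CC)(Cc2ccc(O[Si](C(C)C)(C(C)C)C(C)C)c(OC)c2)CO
F11 | step 13 | primary 4-methylbenzenesulfonate of F10 | O[C@@H](c2cc(OC)c(OCc3ccc(O[Si](C(C)C)(C(C)C)C(C)C)c(OC)c3)c(c2)CC=C)[C@@H](CO[Si](C)(C)C(C)(C)C)[C@@](O[Si](CC)(CC)CC)(Cc2ccc(O[Si](C(C)C)(C(C)C)C(C)C)c(OC)c2)COS(=O)(=O)c2ccc(C)cc2
A1 | alternative 1 | (2R,3R)-cis-2-[4-(tert-butyldimethylsilyloxy)-3-methoxyphenyl]-3-[(tert-butyldimethylsilyloxy)methyl]-7-methoxy-2,3-dihydro-1-benzofuran-5-carbaldehyde | O=Cc1cc(OC)c2c(c1)[C@H](CO[Si](C)(C)C(C)(C)C)[C@H](c1ccc(O[Si](C)(C)C(C)(C)C)c(OC)c1)O2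
A2 | alternative 1 | methyl (E)-4-(tert-butyldimethylsilyloxy)-2-[(4,4,5,5-tetramethyl-1,3,2-dioxaborolan-2-yl)methyl]but-2-enoate | COC(=O)/C(CB1OC(C)(C)C(C)(C)O1)=C/CO[Si](C)(C)C(C)(C)C
A3 | alternative 1 | cis-5-aryl-4-(silyloxymethyl)-3-methylenedihydrofuran-2-one carrying the silylated ring C | C=C1C(=O)O[C@@H](c2cc(OC)c3c(c2)[C@H](CO[Si](C)(C)C(C)(C)C)[C@H](c2ccc(O[Si](C)(C)C(C)(C)C)c(OC)c2)O3)[C@H]1CO[Si](C)(C)C(C)(C)C
A4 | alternative 2 | syn-aldol-derived phenol diol: 2-(1,3-dioxolan-2-yl)-substituted 2-hydroxy-3-methoxyphenyl carbinol with CH2OTBS and pivaloyloxy-methoxyphenyl groups | O1CCOC1c1cc(OC)c(O)c(c1)[C@H](CO[Si](C)(C)C(C)(C)C)[C@H](O)c1ccc(OC(=O)C(C)(C)C)c(OC)c1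
A5 | alternative 2 | cis-2-aryl-3-(silyloxymethyl)-7-methoxy-2,3-dihydrobenzofuran-5-carbaldehyde dioxolane acetal (aryl pivalate) | O1CCOC1c1cc(OC)c2c(c1)[C@H](CO[Si](C)(C)C(C)(C)C)[C@H](c1ccc(OC(=O)C(C)(C)C)c(OC)c1)O2
A6 | alternative 3 | propargylic alcohol from alkynylation of A1 with the 3-aryl-1-propyne | O[C@@H](c2cc(OC)c3c(c2)[C@H](CO[Si](C)(C)C(C)(C)C)[C@H](c2ccc(O[Si](C)(C)C(C)(C)C)c(OC)c2)O3)C#CCc1ccc(O[Si](C)(C)C(C)(C)C)c(OC)c1
A7 | alternative 3 | 5-aryl-3-benzyl-4-(silylmethyl)furan-2(5H)-one carrying the silylated ring C | O=C1O[C@@H](c2cc(OC)c3c(c2)[C@H](CO[Si](C)(C)C(C)(C)C)[C@H](c2ccc(O[Si](C)(C)C(C)(C)C)c(OC)c2)O3)C(C[Si](C)(C)OC(C)C)=C1Cc1ccc(O[Si](C)(C)C(C)(C)C)c(OC)c1
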